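## Retrosynthetic overview

1. The target ⇐ selective 4‑hydroxybenzoylation of the secondary OH of 8α,9α‑epoxy diol 14 ⇐ hydroxyl‑directed epoxidation of diol 12.
2. The seven‑membered ring is closed last among the carbocycles, by ring‑closing metathesis at C8=C9 of a trans‑1,2‑disubstituted cyclopentane (allyl on C1, 1‑hydroxy‑3‑methylbut‑3‑enyl on C5).
3. The C6 carbinol ⇐ chelation‑controlled methallyl addition to the aldehyde released from a cis‑fused cyclopentane β‑lactone.
4. The C1 quaternary centre ⇐ Markovnikov radical hydroallylation of a 2‑methylidene β‑lactone on its convex face.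
5. The cyclopentane and the C4/C5 stereocentres come first: isothiourea‑catalysed aldol‑lactonization of an achiral keto acid built from 3‑methylbutan‑2‑one, 3‑chloro‑2‑(chloromethyl)prop‑1‑ene and CO. Ring order: cyclopentane (+ β‑lactone) → cycloheptene → epoxide.

Notation: daucane numbering is used in the explanations (C1 quaternary C–Me, C4 carbinol bearing iPr, C5 ring‑fusion CH, C6 ester carbon, C8/C9 epoxide carbons).

Assumption: (R)‑HBTM is taken to give the (1R,5R) β‑lactone 7; if the sense of induction is the opposite, (S)‑HBTM is used instead.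

## Route

**Step 1**
Reactants: 1, 3‑methylbutan‑2‑one; 2, 3‑chloro‑2‑(chloromethyl)prop‑1‑ene
Product: 3, 6‑(chloromethyl)‑2‑methylhept‑6‑en‑3‑one
Conditions: LDA (1.05 equiv), THF, −78 °C; then add to 2 (3 equiv), DMPU, −78 → 0 °C
Reagents that add atoms: 3‑chloro‑2‑(chloromethyl)prop‑1‑ene (2), C=C(CCl)CCl
Why: Kinetic deprotonation of the methyl ketone on the CH3 side followed by SN2 enolate alkylation with an excess of the symmetrical bis‑allylic chloride gives the mono‑alkylated ketone; no stereocentre is formed.

**Step 2**
Reactants: 3; 4, carbon monoxide; 5, water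
Product: 6, 7‑methyl‑3‑methylidene‑6‑oxooctanoic acid
Conditions: PdCl2(PPh3)2 (2 mol %), CO (1 atm), K2CO3, THF–H2O, 40 °C; then acidify to pH 3
Reagents that add atoms: carbon monoxide (4), [C-]#[O+]; water (5), O
Why: Pd‑catalysed hydroxycarbonylation of the allylic chloride proceeds through a 2‑substituted π‑allyl whose two termini are equivalent, so CO insertion and hydrolysis can only give the β,γ‑unsaturated acid; no stereocentre is formed.

**Step 3**
Reactants: 6
Product: 7, (1R,5R)‑2‑methylidene‑5‑(propan‑2‑yl)‑6‑oxabicyclo[3.2.0]heptan‑7‑one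
Conditions: (R)‑HBTM (20 mol %), TsCl, i‑Pr2NEt, CH2Cl2, 23 °C, slow addition of 6
Reagents that add atoms: none
Why: Nucleophile‑catalysed aldol‑lactonization: the acyl isothiouronium is deprotonated to a chiral ammonium enolate that attacks the isopropyl ketone in a 5‑(enolexo)‑exo‑trig aldol and then lactonizes to release the catalyst, so the cis ring fusion (C4–O cis to C5–C6) is enforced by the four‑membered ring and the catalyst sets the absolute configuration of the first two stereocentres (C4, C5).

**Step 4**
Reactants: 7; 8, allyl phenyl sulfone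
Product: 9, (1R,2R,5R)‑2‑methyl‑5‑(propan‑2‑yl)‑2‑(prop‑2‑en‑1‑yl)‑6‑oxabicyclo[3.2.0]heptan‑7‑one
Conditions: Fe(acac)3 (30 mol %), Ph(i‑PrO)SiH2 (2.5 equiv), 8 (5 equiv), THF/i‑PrOH, 23–40 °C
Reagents that add atoms: allyl phenyl sulfone (8), C=CCS(=O)(=O)c1ccccc1
Why: Proposed new method: iron‑hydride hydrogen‑atom transfer to the CH2 terminus of the 1,1‑disubstituted alkene gives the tertiary C1 radical (Markovnikov), which adds to the unactivated allyl sulfone and β‑fragments (SH2′), the expelled PhSO2• being reduced by Fe(II) to sulfinate to close the Fe(II)/Fe(III) cycle; the radical is trapped on the convex face of the bicyclo[3.2.0] core, anti to the lactone carbonyl on the adjacent bridgehead, so allyl ends trans and methyl cis to the lactone; the closest known reactions are MHAT reductive olefin coupling with Michael acceptors (Giese type), MHAT hydrofunctionalization with sulfonyl‑X radical traps and Keck allylation, and this hydroallylation with a parent allyl sulfone to make a quaternary stereocentre next to a β‑lactone is, as far as I know, not established.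

**Step 5**
Reactants: 9; 10, 2‑methylallylmagnesium chloride
Product: 11, (1R,2S,3R)‑2‑[(1S)‑1‑hydroxy‑3‑methylbut‑3‑en‑1‑yl]‑3‑methyl‑1‑(propan‑2‑yl)‑3‑(prop‑2‑en‑1‑yl)cyclopentan‑1‑ol
Conditions: DIBAL‑H (1.05 equiv), CH2Cl2, −78 °C; then 10 (3.5 equiv, THF), −78 → −30 °C; Rochelle salt work‑up (one pot)
Reagents that add atoms: 2‑methylallylmagnesium chloride (10), CC(=C)C[Mg]Cl
Why: Semi‑reduction of the strained lactone reveals a β‑metal‑alkoxy aldehyde that reacts under 1,3‑chelation (Cram–Reetz) control, the Grignard reagent adding to the chelated carbonyl from the side of the α‑C–H, anti to the neighbouring quaternary carbon, which gives the (S) carbinol at C6.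

**Step 6**
Reactants: 11
Product: 12, (3R,3aS,4S,8aR)‑6,8a‑dimethyl‑3‑(propan‑2‑yl)‑1,2,3,3a,4,5,8,8a‑octahydroazulene‑3,4‑diol
Conditions: Hoveyda–Grubbs II (5 mol %), toluene (5 mM), 80 °C
Reagents that add atoms: none
Why: Ring‑closing metathesis of the allyl and methallyl groups (ethylene lost) forms the trisubstituted cycloheptene, and because the two arms are trans on the cyclopentane the trans‑fused hydroazulene results with no stereocentre touched.

**Step 7**
Reactants: 12; 13, tert‑butyl hydroperoxide
Product: 14, 8α,9α‑epoxy diol (with the C8–C9 epoxide oxygen cis to the 6‑OH; daucane 1R,4R,5S,6S,8R,9S)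
Conditions: VO(acac)2 (5 mol %), t‑BuOOH (1.5 equiv), CH2Cl2, 0 → 23 °C
Reagents that add atoms: tert‑butyl hydroperoxide (13), CC(C)(C)OO
Why: Vanadium‑catalysed hydroxyl‑directed epoxidation delivers oxygen from the homoallylic 6α‑OH to the α face of C8=C9, which is also the face away from the angular methyl, setting C8 (R) and C9 (S).

**Step 8**
Reactants: 14; 15, 4‑acetoxybenzoyl chloride
Product: 16, target
Conditions: 15 (1.5 equiv), DMAP, Et3N, CH2Cl2, 0 → 23 °C; then pyrrolidine, 23 °C (one pot)
Reagents that add atoms: 4‑acetoxybenzoyl chloride (15), CC(=O)Oc1ccc(cc1)C(Cl)=O (the acetyl group is removed again)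
Why: DMAP‑catalysed acylation takes the secondary C6‑OH and leaves the tertiary C4‑OH, and aminolysis then cleaves the aryl acetate much faster than the hindered alkyl benzoate, with the epoxide and all stereocentres untouched.

## Compound list

1 | 3‑methylbutan‑2‑one | CC(C)C(C)=O | starting material
2 | 3‑chloro‑2‑(chloromethyl)prop‑1‑ene | C=C(CCl)CCl | starting material
3 | 6‑(chloromethyl)‑2‑methylhept‑6‑en‑3‑one | CC(C)C(=O)CCC(=C)CCl | intermediate
4 | carbon monoxide | [C-]#[O+] | starting material
5 | water | O | starting material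
6 | 7‑methyl‑3‑methylidene‑6‑oxooctanoic acid | CC(C)C(=O)CCC(=C)CC(=O)O | intermediate
7 | (1R,5R)‑2‑methylidene‑5‑(propan‑2‑yl)‑6‑oxabicyclo[3.2.0]heptan‑7‑one | O=C1O[C@@]2(C(C)C)CCC(=C)[C@@H]12 | intermediate
8 | allyl phenyl sulfone | C=CCS(=O)(=O)c1ccccc1 | starting material
9 | (1R,2R,5R)‑2‑methyl‑5‑(propan‑2‑yl)‑2‑(prop‑2‑en‑1‑yl)‑6‑oxabicyclo[3.2.0]heptan‑7‑one | O=C1O[C@@]2(C(C)C)CC[C@](C)(CC=C)[C@@H]12 | intermediate
10 | 2‑methylallylmagnesium chloride | CC(=C)C[Mg]Cl | starting material
11 | (1R,2S,3R)‑2‑[(1S)‑1‑hydroxy‑3‑methylbut‑3‑en‑1‑yl]‑3‑methyl‑1‑(propan‑2‑yl)‑3‑(prop‑2‑en‑1‑yl)cyclopentan‑1‑ol | CC(C)[C@]1(O)CC[C@](C)(CC=C)[C@H]1[C@@H](O)CC(C)=C | intermediate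
12 | (3R,3aS,4S,8aR)‑6,8a‑dimethyl‑3‑(propan‑2‑yl)‑1,2,3,3a,4,5,8,8a‑octahydroazulene‑3,4‑diol | CC(C)[C@]1(O)CC[C@]2(C)CC=C(C)C[C@H](O)[C@H]21 | intermediate
13 | tert‑butyl hydroperoxide | CC(C)(C)OO | starting material
14 | 8α,9α‑epoxy diol | CC(C)[C@]1(O)CC[C@]2(C)C[C@@H]3O[C@]3(C)C[C@H](O)[C@H]21 | intermediate
15 | 4‑acetoxybenzoyl chloride | CC(=O)Oc1ccc(cc1)C(Cl)=O | starting material
16 | target | CC(C)[C@]1(O)CC[C@]2(C)C[C@@H]3O[C@]3(C)C[C@H](OC(=O)c3ccc(O)cc3)[C@H]21 | target

## Step count and risks

Total steps: 8. Longest linear sequence: 8 (from 3‑methylbutan‑2‑one).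

Steps most likely to fail:

1. **Step 4 (proposed new hydroallylation).** The tertiary radical may be reduced faster than it adds to the unactivated allyl sulfone, and the facial selectivity is only argued, not demonstrated. Fallback with known chemistry: MHAT Markovnikov hydrobromination of 7 (Co(acac)2, t‑BuOOH, Et3SiH, TsBr) to the tertiary bromide, then Keck radical allylation (allyltributylstannane, AIBN, 80 °C). This goes through the same C1 radical, so the same facial argument applies, at the cost of one step.
2. **Step 3 (aldol‑lactonization onto a hindered isopropyl ketone).** The ring closure may be slow, and the β,γ‑unsaturated acyl ammonium can isomerize. An endocyclic alkene isomer of 7 would still converge in step 4, since it gives the same radical. Fallback: change to enamine catalysis, using the corresponding keto‑aldehyde (7‑methyl‑3‑methylidene‑6‑oxooctanal) in a proline‑type 5‑enolexo aldolization, then Pinnick oxidation and lactonization to reach 7.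
3. **Step 5 (one‑pot semi‑reduction and methallylation).** Over‑reduction to the diol or retro‑aldol opening of the β‑alkoxy aldehyde are the risks. Fallback: open 9 to the Weinreb amide (Me2AlN(OMe)Me), add 10 to give the β‑hydroxy methallyl ketone, close the ring by metathesis, and then reduce the bicyclic ketone with Me4NBH(OAc)3. In the bicyclic ketone, hydride is delivered intramolecularly from the 4β‑OH, which gives the 6α‑alcohol 12.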